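The synthesis rests on reading the trans-diaxial C4a/C5 diol of ring B as the hydrolysed epoxide of a C4a=C5 alkene. Both carbinol carbons can then start as carbonyl carbons of like polarity. One low-valent titanium coupling joins the ring A enone carbonyl (C4a) to the side-chain methyl ketone (C5). In a single operation it closes six-membered ring B and installs the tetrasubstituted alkene of a C3=C4/C4a=C5 diene. The precursor is a cyclohexenone that already carries the camphor-derived cyclopentyl group at C3, a spiro-dioxolane at C2, the quaternary C8a and the C8 carbinol. Both future bromides travel as silyl ethers of inverted configuration.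

Key step: step 18

**Conventions:** The bicycle is numbered as naphthalen-2(1H)-one. Ring A is C1–C4, C4a, C8a and ring B is C4a, C5–C8, C8a. The cyclopentane (ring C) has primed numbers, with C1' bonded to C3. β is the face of the C8a methyl and α is the other face. TBS = tert-butyldimethylsilyl. "Silyloxycyclopentyl unit" means (1S,3S)-3-(TBSO)-1,2,2-trimethylcyclopentyl, with OTBS trans to the C1' bond that leads to ring A.

**Remark on C3':** In camphoric acid the carbon substituent at C3' lies on the face of the C1' carboxyl, which is the face the bromine must finally occupy. Bromide enters with inversion, so the oxygen must sit on the opposite face. C3' is therefore taken through a ketone and set by reagent control, not by a retentive degradation.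

**Remark on C2:** A dimethyl ketal next to the growing diene would ionise easily under titanium and zinc chlorides. It is exchanged early for a spiro-dioxolane, whose tethered oxygen re-closes.

**Remark on C8a/C8:** The ring C stereocentres are too remote to bias C8a. C8a and C8 are therefore set by two separate catalyst-controlled reactions.

**Assumption:** (1R,4S)-camphanic acid is taken as commercially available. Otherwise it is made from (1S,3R)-camphoric acid by α-bromination and hydrolysis.

## Route

Step 1
Reactants: 1 (1R,4S)-camphanic acid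
Product: 2 (1R,3S)-1,3-bis(hydroxymethyl)-2,2,3-trimethylcyclopentan-1-ol
Conditions: LiAlH4, THF, 0 °C to reflux; H2O quench
Reagents that add atoms: none
Why: Exhaustive LiAlH4 reduction of the acid and of the bridged lactone frees the tertiary C3' alcohol beside a new CH2OH group and touches neither stereocentre.

Step 2
Reactants: 2 (1R,3S)-1,3-bis(hydroxymethyl)-2,2,3-trimethylcyclopentan-1-ol
Product: 3 (S)-3-(hydroxymethyl)-2,2,3-trimethylcyclopentan-1-one
Conditions: NaIO4, THF–H2O, 0 °C to rt
Reagents that add atoms: none
Why: Periodate glycol cleavage removes the CH2OH carbon of the 1,2-diol and turns C3' into a ketone, while the isolated neopentyl CH2OH at C1' has no vicinal partner and survives.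

Step 3
Reactants: 3 (S)-3-(hydroxymethyl)-2,2,3-trimethylcyclopentan-1-one
Product: 4 (1S,3S)-3-(hydroxymethyl)-2,2,3-trimethylcyclopentan-1-ol (OH trans to CH2OH)
Conditions: (R)-Me-CBS oxazaborolidine (15 mol %), BH3·SMe2, THF, −20 °C; MeOH, then H2O
Reagents that add atoms: none
Why: In this Corey–Bakshi–Shibata reduction the catalyst distinguishes the quaternary C2' flank from the C4' methylene, so the (R)-catalyst should deliver hydride on the face that carries CH2OH (the alkoxyborane of the free alcohol can only reinforce this) and set (S)-C3' with oxygen trans to CH2OH.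

Step 4
Reactants: 4 (1S,3S)-3-(hydroxymethyl)-2,2,3-trimethylcyclopentan-1-ol
Product: 5 (1S,3S)-3-hydroxy-1,2,2-trimethylcyclopentane-1-carboxylic acid
Conditions: TEMPO (cat.), PhI(OAc)2, MeCN–H2O, rt
Reagents that add atoms: water, O
Why: The oxoammonium (TEMPO) oxidation prefers the primary alcohol to the hindered secondary one and runs through the aldehyde hydrate to the acid, which cannot lactonise because OH and CO2H are trans.

Step 5
Reactants: 5 (1S,3S)-3-hydroxy-1,2,2-trimethylcyclopentane-1-carboxylic acid
Product: 7 (1S,3S)-3-(tert-butyldimethylsilyloxy)-1,2,2-trimethylcyclopentane-1-carboxylic acid, via bis-silyl derivative 6 (not isolated)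
Conditions: TBSOTf, 2,6-lutidine, CH2Cl2, 0 °C; then AcOH–THF–H2O, rt
Reagents that add atoms: tert-butyldimethylsilyl triflate, CC(C)(C)[Si](C)(C)OS(=O)(=O)C(F)(F)F
Why: Silyl triflate silylation covers the hindered alcohol and the acid alike, and the far more labile silyl ester is hydrolysed selectively afterwards.

Step 6
Reactants: 7 (1S,3S)-3-(tert-butyldimethylsilyloxy)-1,2,2-trimethylcyclopentane-1-carboxylic acid
Product: 8 1-[(1S,3S)-3-(tert-butyldimethylsilyloxy)-1,2,2-trimethylcyclopentyl]ethan-1-one
Conditions: MeLi, Et2O, 0 °C to rt; poured into ice-water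
Reagents that add atoms: methyllithium, [Li]C
Why: Addition of MeLi to the lithium carboxylate gives a geminal dilithium diolate that collapses to the methyl ketone only on quenching, which is the standard ketone synthesis from hindered acids.

Step 7
Reactants: 8 1-[(1S,3S)-3-(tert-butyldimethylsilyloxy)-1,2,2-trimethylcyclopentyl]ethan-1-one
Product: 9 2,4,6-triisopropylbenzenesulfonylhydrazone of 8
Conditions: 2,4,6-triisopropylbenzenesulfonohydrazide, PPTS (cat.), THF, rt
Reagents that add atoms: 2,4,6-triisopropylbenzenesulfonohydrazide, NNS(=O)(=O)c1c(C(C)C)cc(C(C)C)cc1C(C)C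
Why: Hydrazone condensation works on pinacolone-type ketones, and the bulk of C1' turns the N–N bond toward the methyl group, as the next deprotonation requires.

Step 8
Reactants: 9 2,4,6-triisopropylbenzenesulfonylhydrazone of 8
Product: 12 Fischer carbene complex (CO)5Cr=C(OMe)–C(=CH2)–[silyloxycyclopentyl unit], via vinyllithium 10 (not isolated), via lithium acylchromate 11 (not isolated)
Conditions: n-BuLi, THF, −78 to 0 °C; Cr(CO)6, THF, 0 °C to rt; MeOTf, CH2Cl2, 0 °C
Reagents that add atoms: Cr(CO)6, O=C=[Cr](=C=O)(=C=O)(=C=O)(=C=O)=C=O; methyl triflate, COS(=O)(=O)C(F)(F)F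
Why: The Shapiro reaction (only the methyl group has α-hydrogens) gives the 1-substituted vinyllithium, which adds to a CO ligand, and O-methylation of the acylate completes the standard Fischer carbene synthesis.

Step 9
Reactants: 12 Fischer carbene complex; 13 propyne
Product: 14 4-methoxy-2-methyl-5-[silyloxycyclopentyl unit]phenol
Conditions: 13 (excess), THF, 50 °C, sealed tube; then air, rt
Reagents that add atoms: none
Why: The Dötz benzannulation (alkyne insertion, CO insertion, electrocyclisation of the vinylketene) builds ring A as a 4-methoxyphenol, and the terminal alkyne puts its substituted carbon next to the CO-derived carbon, so the methyl group ends at C8a and the methoxy group at C2 beside ring C.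

Step 10
Reactants: 14 4-methoxy-2-methyl-5-[silyloxycyclopentyl unit]phenol
Product: 15 4,4-dimethoxy-2-methyl-5-[silyloxycyclopentyl unit]cyclohexa-2,5-dien-1-one
Conditions: PhI(OAc)2, MeOH, 0 °C
Reagents that add atoms: methanol, CO
Why: Hypervalent-iodine oxidative dearomatisation of a 4-alkoxyphenol traps methanol at the para carbon C2 and so differentiates the two ring A oxygens as C4a ketone and C2 ketal.

Step 11
Reactants: 15 4,4-dimethoxy-2-methyl-5-[silyloxycyclopentyl unit]cyclohexa-2,5-dien-1-one
Product: 16 9-methyl-6-[silyloxycyclopentyl unit]-1,4-dioxaspiro[4.5]deca-6,9-dien-8-one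
Conditions: HOCH2CH2OH, BF3·OEt2 (cat.), DME, 0 °C to rt
Reagents that add atoms: ethylene glycol, OCCO
Why: Lewis-acid transketalisation of a quinone dimethyl monoketal is driven by ring formation and by relief of crowding beside C1', and gives the more ionisation-resistant spiro-dioxolane.

Step 12
Reactants: 16 9-methyl-6-[silyloxycyclopentyl unit]-1,4-dioxaspiro[4.5]deca-6,9-dien-8-one; 17 allyl chloroformate
Product: 19 allyl dienol carbonate (C4a–OCO2allyl; C4a=C8a; C3=C4; C1H2), via lithium enolate 18 (not isolated)
Conditions: LiBH(s-Bu)3, THF, −78 °C; then 17, −78 to 0 °C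
Reagents that add atoms: none
Why: Conjugate hydride reduction of the cross-conjugated dienone can only reach the unsubstituted β-carbon C1 (C3 is blocked), and the regiodefined tetrasubstituted enolate is acylated on oxygen by the hard chloroformate, as in reductive enol triflate formation.

Step 13
Reactants: 19 allyl dienol carbonate
Product: 20 (9S)-9-allyl-9-methyl-6-[silyloxycyclopentyl unit]-1,4-dioxaspiro[4.5]dec-6-en-8-one (C8a quaternary, methyl β)
Conditions: Pd2(dba)3 (cat.), (R)-t-Bu-PHOX (cat.), toluene, 25–30 °C
Reagents that add atoms: none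
Why: In this decarboxylative asymmetric allylic alkylation (Tsuji allylation), zerovalent palladium ionises the carbonate, CO2 is lost, and the PHOX ligand rather than remote ring C chooses the enolate face, so the (R)-ligand should give (S)-C8a, by analogy with 2-methylcyclohexanone-derived enol carbonates.

Step 14
Reactants: 20 (9S)-9-allyl-9-methyl ketone
Product: 21 2-[(9S)-9-methyl-8-oxo-6-[silyloxycyclopentyl unit]-1,4-dioxaspiro[4.5]dec-6-en-9-yl]acetaldehyde
Conditions: O3, CH2Cl2, −78 °C (Sudan red end point); PPh3, −78 °C to rt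
Reagents that add atoms: ozone, [O-][O+]=O
Why: Ozonolysis takes the electron-rich monosubstituted alkene much faster than the hindered, electron-poor C3=C4 enone bond, and leaves C8 and C7 as CH2–CHO.

Step 15
Reactants: 21 aldehyde; 22 diethyl (2-oxopropyl)phosphonate
Product: 24 (8R,8aR)-γ-(anilinooxy) (E)-enone (C8–ONHPh; C7=C6; C5 methyl ketone), via aminoxy aldehyde 23 (not isolated)
Conditions: PhNO, D-proline (cat.), DMSO, rt; then 22, Cs2CO3, 0 °C to rt
Reagents that add atoms: nitrosobenzene, O=Nc1ccccc1
Why: In the proline-catalysed α-aminoxylation the enamine of 21 attacks the oxygen of acid-activated PhNO from the face fixed by the catalyst, so D-proline should set C8 (S in 23, oxygen destined to be 8α) regardless of C8a, and the Horner–Wadsworth–Emmons olefination in the same flask adds C6, C5 and the methyl group before the aldehyde can epimerise.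

Step 16
Reactants: 24 γ-(anilinooxy) enone
Product: 25 (8R,8aR)-γ-hydroxy methyl ketone (C8–OH free)
Conditions: H2 (1 atm), Pd/C, EtOAc, rt
Reagents that add atoms: none
Why: Heterogeneous hydrogenation saturates the disubstituted side-chain alkene and hydrogenolyses the weak N–O bond, whereas the ring enone, trisubstituted and wedged between C1' and the spiro-ketal, is too hindered to bind.

Step 17
Reactants: 25 γ-hydroxy methyl ketone
Product: 26 (8R,8aR)-bis-silyl keto-enone (C4a enone ketone; C2 dioxolane; C8a methyl; side chain C8H(OTBS)–C7H2–C6H2–C5(=O)CH3)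
Conditions: TBSOTf, 2,6-lutidine, CH2Cl2, −78 to 0 °C
Reagents that add atoms: tert-butyldimethylsilyl triflate, CC(C)(C)[Si](C)(C)OS(=O)(=O)C(F)(F)F
Why: Silyl triflate silylation reaches the neopentylic carbinol, while the hindered pyridine base does not enolise the methyl ketone at low temperature.

Step 18
Reactants: 26 bis-silyl keto-enone
Product: 28 (8R,8aS)-C3=C4/C4a=C5 dienyl dioxolane bis-silyl ether (ring B closed), via titanium pinacolate 27 (not isolated)
Conditions: TiCl3(DME)1.5, Zn–Cu couple, DME, reflux (slurry pre-formed); 26 added by syringe pump over about 30 h, then reflux; aq. K2CO3 work-up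
Reagents that add atoms: none
Why: Electron transfer from the low-valent titanium surface gives titanium-bound ketyls, first at the more easily reduced enone carbonyl C4a; C4a–C5 bond formation gives the pinacolate 27, and at reflux both C–O bonds break (the allylic C4a–O first) to release the C4a=C5 alkene. The closest known reaction type is the intramolecular McMurry coupling of diketones and of enone-carbonyl pairs to tetrasubstituted cycloalkenes and ring-fused conjugated dienes. Ring B closes as a six-membered ring, 6-exo-trig at the accepting carbonyl, with both oxygens outside the ring. No stereocentre is created, the configuration of 27 is erased, and C8 and C8a cannot epimerise because C8a is quaternary and C8 has no acidic hydrogen. The step needs intramolecular carbonyl–carbonyl coupling in preference to coupling through C3, to dimerisation and to loss of the C2 oxygen: C3 is shielded by quaternary C1' and the spiro-ketal, slow addition keeps the substrate dilute, and the tethered dioxolane re-closes after any Lewis-acid ionisation. The two silyl ethers stand in for the bromides, which the reagent would reduce.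

Step 19
Reactants: 28 dienyl dioxolane bis-silyl ether
Product: 29 (8R,8aS)-8α-hydroxy-3-[(1S,3S)-3-hydroxy-1,2,2-trimethylcyclopentyl]-5,8a-dimethyl-6,7,8,8a-tetrahydronaphthalen-2(1H)-one
Conditions: aq. HF, MeCN, rt
Reagents that add atoms: water, O
Why: Acidic fluoride removes both silyl ethers and hydrolyses the doubly allylic ketal in one operation to the acid-stable linear dienone without touching a stereocentre.

Step 20
Reactants: 29 dienone diol
Product: 30 (8S,8aS)-8β-bromo-3-[(1R,3R)-3-bromo-1,2,2-trimethylcyclopentyl]-5,8a-dimethyl-6,7,8,8a-tetrahydronaphthalen-2(1H)-one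
Conditions: CBr4, PPh3, toluene, 70 °C
Reagents that add atoms: carbon tetrabromide, BrC(Br)(Br)Br
Why: In the Appel reaction bromide displaces both alkoxyphosphonium groups by SN2 with inversion, a conversion known for axial neopentylic cyclohexanols and 2,2-dimethylcyclopentanols, so 8α-O becomes equatorial 8β-Br and the 3'-O trans to ring A becomes Br cis to it, while the electron-poor dienone disfavours a methyl shift from C8a.

Step 21
Reactants: 30 dibromo dienone
Product: 31 4aα,5α-epoxide of 30
Conditions: mCPBA, Na2HPO4, CH2Cl2, 0 °C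
Reagents that add atoms: 3-chloroperbenzoic acid, OOC(=O)c1cccc(Cl)c1
Why: In the Prilezhaev epoxidation the peracid selects the more electron-rich tetrasubstituted γ,δ-alkene of the dienone and approaches from the α face, opposite the axial C8a methyl, which fixes the C4a–O bond as α.

Step 22
Reactants: 31 4aα,5α-epoxide
Product: 32 target, (4aR,5R,8S,8aS)-8-bromo-3-[(1R,3R)-3-bromo-1,2,2-trimethylcyclopentyl]-4a,5-dihydroxy-5,8a-dimethyl-4a,5,6,7,8,8a-hexahydronaphthalen-2(1H)-one
Conditions: HClO4 (cat.), THF–H2O, 0 °C to rt
Reagents that add atoms: water, O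
Why: Acid-catalysed epoxide hydrolysis follows the Fürst–Plattner rule: the C5–O bond breaks because positive charge at C4a is disfavoured by the enone, and water enters C5 from the β face with inversion to give the trans-diaxial 4aα,5β-diol with the C5 methyl equatorial.

## Compound list

1 | (1R,4S)-camphanic acid | CC1(C)[C@@]2(C(=O)O)CC[C@]1(C)C(=O)O2 | starting material
2 | (1R,3S)-1,3-bis(hydroxymethyl)-2,2,3-trimethylcyclopentan-1-ol | CC1(C)[C@@](O)(CO)CC[C@]1(C)CO | intermediate
3 | (S)-3-(hydroxymethyl)-2,2,3-trimethylcyclopentan-1-one | CC1(C)C(=O)CC[C@]1(C)CO | intermediate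
4 | (1S,3S)-3-(hydroxymethyl)-2,2,3-trimethylcyclopentan-1-ol | CC1(C)[C@@H](O)CC[C@]1(C)CO | intermediate
5 | (1S,3S)-3-hydroxy-1,2,2-trimethylcyclopentane-1-carboxylic acid | CC1(C)[C@@H](O)CC[C@]1(C)C(=O)O | intermediate
6 | TBS ether TBS ester of 5 | CC1(C)[C@@H](O[Si](C)(C)C(C)(C)C)CC[C@]1(C)C(=O)O[Si](C)(C)C(C)(C)C | intermediate
7 | (1S,3S)-3-(TBSO)-1,2,2-trimethylcyclopentane-1-carboxylic acid | CC1(C)[C@@H](O[Si](C)(C)C(C)(C)C)CC[C@]1(C)C(=O)O | intermediate
8 | 1-[(1S,3S)-3-(TBSO)-1,2,2-trimethylcyclopentyl]ethan-1-one | CC1(C)[C@@H](O[Si](C)(C)C(C)(C)C)CC[C@]1(C)C(C)=O | intermediate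
9 | 2,4,6-triisopropylbenzenesulfonylhydrazone of 8 | CC1(C)[C@@H](O[Si](C)(C)C(C)(C)C)CC[C@]1(C)C(C)=NNS(=O)(=O)c1c(C(C)C)cc(C(C)C)cc1C(C)C | intermediate
10 | 1-(silyloxycyclopentyl)vinyllithium, configuration as in 8 | CC1(C)[C@@H](O[Si](C)(C)C(C)(C)C)CC[C@]1(C)C([Li])=C | intermediate
11 | lithium acylchromate (CO)5Cr=C(OLi)–C(=CH2)–cyclopentyl | CC1(C)[C@@H](O[Si](C)(C)C(C)(C)C)CC[C@]1(C)C(=C)C(O[Li])=[Cr](=C=O)(=C=O)(=C=O)(=C=O)=C=O | intermediate
12 | Fischer carbene (CO)5Cr=C(OMe)–C(=CH2)–cyclopentyl | CC1(C)[C@@H](O[Si](C)(C)C(C)(C)C)CC[C@]1(C)C(=C)C(OC)=[Cr](=C=O)(=C=O)(=C=O)(=C=O)=C=O | intermediate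
13 | propyne | CC#C | starting material
14 | 4-methoxy-2-methyl-5-[(1S,3S)-3-(TBSO)-1,2,2-trimethylcyclopentyl]phenol | CC1(C)[C@@H](O[Si](C)(C)C(C)(C)C)CC[C@]1(C)c1cc(O)c(C)cc1OC | intermediate
15 | quinone dimethyl monoketal | CC1(C)[C@@H](O[Si](C)(C)C(C)(C)C)CC[C@]1(C)C1=CC(=O)C(C)=CC1(OC)OC | intermediate
16 | quinone mono(ethylene ketal) | CC1(C)[C@@H](O[Si](C)(C)C(C)(C)C)CC[C@]1(C)C1=CC(=O)C(C)=CC12OCCO2 | intermediate
17 | allyl chloroformate | C=CCOC(=O)Cl | starting material
18 | lithium cross-conjugated dienolate | CC1(C)[C@@H](O[Si](C)(C)C(C)(C)C)CC[C@]1(C)C1=CC(O[Li])=C(C)CC12OCCO2 | intermediate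
19 | allyl dienol carbonate | CC1(C)[C@@H](O[Si](C)(C)C(C)(C)C)CC[C@]1(C)C1=CC(OC(=O)OCC=C)=C(C)CC12OCCO2 | intermediate
20 | (S)-C8a allyl methyl ketone | CC1(C)[C@@H](O[Si](C)(C)C(C)(C)C)CC[C@]1(C)C1=CC(=O)[C@@](C)(CC=C)CC12OCCO2 | intermediate
21 | C7 aldehyde | CC1(C)[C@@H](O[Si](C)(C)C(C)(C)C)CC[C@]1(C)C1=CC(=O)[C@@](C)(CC=O)CC12OCCO2 | intermediate
22 | diethyl (2-oxopropyl)phosphonate | CCOP(=O)(CC(C)=O)OCC | starting material
23 | (8S,8aR)-α-(anilinooxy) aldehyde | CC1(C)[C@@H](O[Si](C)(C)C(C)(C)C)CC[C@]1(C)C1=CC(=O)[C@@](C)([C@H](ONc3ccccc3)C=O)CC12OCCO2 | intermediate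
24 | (8R,8aR)-γ-(anilinooxy) (E)-enone | CC1(C)[C@@H](O[Si](C)(C)C(C)(C)C)CC[C@]1(C)C1=CC(=O)[C@@](C)([C@H](ONc3ccccc3)/C=C/C(C)=O)CC12OCCO2 | intermediate
25 | (8R,8aR)-γ-hydroxy methyl ketone | CC1(C)[C@@H](O[Si](C)(C)C(C)(C)C)CC[C@]1(C)C1=CC(=O)[C@@](C)([C@H](O)CCC(C)=O)CC12OCCO2 | intermediate
26 | (8R,8aR)-bis-silyl keto-enone, precursor of the key step | CC1(C)[C@@H](O[Si](C)(C)C(C)(C)C)CC[C@]1(C)C1=CC(=O)[C@@](C)([C@H](O[Si](C)(C)C(C)(C)C)CCC(C)=O)CC12OCCO2 | intermediate
27 | titanium C4a,C5-pinacolate (other ligands on Ti omitted, C4a/C5 configuration immaterial) | CC1(C)[C@@H](O[Si](C)(C)C(C)(C)C)CC[C@]1(C)C1=CC23O[Ti]OC2(C)CC[C@@H](O[Si](C)(C)C(C)(C)C)[C@@]3(C)CC14OCCO4 | intermediate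
28 | (8R,8aS)-dienyl dioxolane bis-silyl ether, product of the key step | CC1(C)[C@@H](O[Si](C)(C)C(C)(C)C)CC[C@]1(C)C1=CC2=C(C)CC[C@@H](O[Si](C)(C)C(C)(C)C)[C@@]2(C)CC13OCCO3 | intermediate
29 | (8R,8aS)-dienone diol | CC1(C)[C@@H](O)CC[C@]1(C)C1=CC2=C(C)CC[C@@H](O)[C@@]2(C)CC1=O | intermediate
30 | (8S,8aS)-dibromo dienone | CC1(C)[C@H](Br)CC[C@]1(C)C1=CC2=C(C)CC[C@H](Br)[C@@]2(C)CC1=O | intermediate
31 | 4aα,5α-epoxy dibromo enone | CC1(C)[C@H](Br)CC[C@]1(C)C1=C[C@]23O[C@@]2(C)CC[C@H](Br)[C@@]3(C)CC1=O | intermediate
32 | CNP0216929.1 | CC1(C)[C@H](Br)CC[C@]1(C)C1=C[C@]2(O)[C@](C)(O)CC[C@H](Br)[C@@]2(C)CC1=O | target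

Total step count: 22.
Longest linear sequence: 22 steps (1 to 32). Compounds 13, 17 and 22 are bought.

## Steps most likely to fail

**1. Step 18.**
- What may go wrong: once the enone has taken up electrons, the C2–O bond may be expelled or ionised. The crowded di-tertiary pinacolate may resist deoxygenation. Two molecules may couple with each other.
- Fallback: bond formation and deoxygenation are separated. Starting from 26, Mg(Hg)/TiCl4 in THF at −10 to 0 °C (pinacol cyclisation, too cold for deoxygenation) should stop at the cis-4aα,5α-diol F1. Deprotonation with n-BuLi followed by thiocarbonyldiimidazole should give the cyclic thionocarbonate F2. Heating it in P(OMe)3 (Corey–Winter olefination, a syn elimination that needs neither Lewis acid nor reducing metal) rejoins the route at 28.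

**2. Step 20.**
- What may go wrong: at either neopentylic centre the alkoxyphosphonium ion may ionise or eliminate before bromide reaches its rear side. That would cause elimination toward C7, a 1,2-methyl shift from C8a or C2', or substitution at only one site.
- Fallback: activation and displacement are separated, and the leaving group becomes an isolable sulfonate. From 29, ClCH2SO2Cl and pyridine should give the bis(chloromethanesulfonate) F3. This is purified and then heated with LiBr in DMF (SN2 with inversion at both centres) to come back at 30.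

**3. Step 12.**
- What may go wrong: hydride may attack the carbonyl carbon C4a instead of C1, followed by aromatisation with loss of the ketal. Alternatively the enolate may be acylated on carbon.
- Fallback: the hydride is delivered by a metal-catalysed 1,4-hydrosilylation, and the enolate is released only in the allylation flask. From 16, Et3SiH and RhCl(PPh3)3 (cat.) in toluene should give the triethylsilyl dienol ether F4. Treating it with diallyl carbonate, Bu4N[Ph3SiF2] and Pd2(dba)3/(R)-t-Bu-PHOX should lead directly to 20, so that 19 is bypassed.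

## Further compounds

F1 | step 18 | cis-4aα,5α-diol (bis-silyl ether, C2 dioxolane) | CC1(C)[C@@H](O[Si](C)(C)C(C)(C)C)CC[C@]1(C)C1=C[C@]2(O)[C@@](C)(O)CC[C@@H](O[Si](C)(C)C(C)(C)C)[C@@]2(C)CC13OCCO3
F2 | step 18 | cyclic thionocarbonate of F1 | CC1(C)[C@@H](O[Si](C)(C)C(C)(C)C)CC[C@]1(C)C1=C[C@@]24OC(=S)O[C@@]4(C)CC[C@@H](O[Si](C)(C)C(C)(C)C)[C@@]2(C)CC13OCCO3
F3 | step 20 | bis(chloromethanesulfonate) of 29 | CC1(C)[C@@H](OS(=O)(=O)CCl)CC[C@]1(C)C1=CC2=C(C)CC[C@@H](OS(=O)(=O)CCl)[C@@]2(C)CC1=O
F4 | step 12 | triethylsilyl dienol ether from 16 | CC1(C)[C@@H](O[Si](C)(C)C(C)(C)C)CC[C@]1(C)C1=CC(O[Si](CC)(CC)CC)=C(C)CC12OCCO2
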